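**Plan**
- Retrosynthetic cuts: first the three O–CH3 bonds; then the diaryl ether bond between the phenol oxygen of the para-phenylene ring (ring B) and the carbon of the trioxygenated ring A that lies between C–OMe and C–H; then the central C–C of both ArCH2–CH2Ar bridges; last the hindered ether between the o-phenylene ring D and the trioxygenated ring C.
- Forward order: Wittig joins ring D to ring A; SNAr joins ring D–OH to ring C; a second Wittig adds ring B; one hydrogenation saturates both bridges and frees both phenols; oxidative dearomatisation/ring closure forms the only ring (17-membered); BBr3 unmasks the four hydroxyls.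
- Enabling feature: ring A is a 5-alkylpyrogallol mono-aryl ether, so its ether carbon sits next to an oxygenated carbon. Carried as a 2-methoxyphenol, ring A can be dearomatised at the methoxy-bearing carbon to an orthoquinol acetate. In that dienone the future ether carbon is the δ-terminus, the bridge-bearing carbon blocks the β-position, and rearomatisation returns all three oxygens in place.
- Stereochemistry: none to set. Alkene geometries are erased by hydrogenation and the sp3 centres of the dearomatised intermediates by rearomatisation.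

Key step: step 6

Assumption: the target has no stereocentre and the 17-membered cyclophane is taken as conformationally mobile, so the request for a single enantiomer calls for no stereocontrol.

**Step 1**
Reactants: 1 4-(benzyloxy)benzyl chloride
Product: 2 [4-(benzyloxy)benzyl]triphenylphosphonium chloride
Conditions: PPh3, toluene, reflux
Reagents that add atoms: triphenylphosphine, c1ccc(cc1)P(c1ccccc1)c1ccccc1
Why: SN2 quaternisation of triphenylphosphine by a benzylic chloride (phosphonium salt formation), with the salt expected to precipitate from toluene.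

**Step 2**
Reactants: 3 (2-hydroxybenzyl)triphenylphosphonium bromide; 4 3-(benzyloxy)-4-methoxybenzaldehyde
Product: 5 2-[2-(3-benzyloxy-4-methoxyphenyl)ethenyl]phenol (E/Z mixture)
Conditions: t-BuOK (2.2 equiv), THF, 0 °C → rt
Reagents that add atoms: none
Why: Wittig olefination in which two equivalents of base generate the phenoxide–ylide of 3, which condenses with aldehyde 4; the E/Z ratio is irrelevant because the alkene is hydrogenated in step 5.

**Step 3**
Reactants: 5 2-[2-(3-benzyloxy-4-methoxyphenyl)ethenyl]phenol; 6 2-fluoro-3,4-dimethoxybenzaldehyde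
Product: 7 2-{2-[2-(3-benzyloxy-4-methoxyphenyl)ethenyl]phenoxy}-3,4-dimethoxybenzaldehyde (E/Z mixture)
Conditions: Cs2CO3, DMSO, 100 °C
Reagents that add atoms: none
Why: SNAr (addition–elimination through a Meisenheimer adduct) in which the fluoride of 6, activated by the ortho formyl group, is displaced by the caesium phenoxide of 5; the benzyl ether and the stilbene are inert to carbonate.

**Step 4**
Reactants: 7 diaryl ether aldehyde; 2 [4-(benzyloxy)benzyl]triphenylphosphonium chloride
Product: 8 bis-stilbene, i.e. 7 with CHO replaced by CH=CH–C6H4-4-OCH2Ph (E/Z mixture at both alkenes)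
Conditions: t-BuOK, THF, 0 °C → rt
Reagents that add atoms: none
Why: Wittig olefination of aryl aldehyde 7 with the semi-stabilised benzylic ylide from 2; the alkene geometry is again of no consequence.

**Step 5**
Reactants: 8 bis-stilbene
Product: 9 5-[2-(2-{6-[2-(4-hydroxyphenyl)ethyl]-2,3-dimethoxyphenoxy}phenyl)ethyl]-2-methoxyphenol
Conditions: H2 (1 atm), 10% Pd/C, EtOAc–MeOH, rt
Reagents that add atoms: none
Why: Heterogeneous catalytic hydrogenation saturates both stilbene C=C bonds and hydrogenolysis removes both benzyl ethers in one operation, while aryl methyl ethers and the diaryl ether are stable.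

**Step 6**
Reactants: 9 seco bis-phenol
Product: 12 macrocyclic tri-O-methyl ether of the target, via orthoquinol acetate 10 (not isolated), via 1,6-adduct dienol 11 (not isolated)
Conditions: PhI(OAc)2 (1.0 equiv), CH2Cl2, −78 → −30 °C; then slow addition to Cs2CO3, MeCN, 0 °C → rt, ≤1 mM, Ar
Reagents that add atoms: none
Why: Proposed new method: PhI(OAc)2 dearomatises the 2-methoxyphenol of ring A at its methoxy-bearing carbon (Wessely acetoxylation, known for 2-alkoxyphenols) to the 6-acetoxy-6-methoxycyclohexa-2,4-dienone 10, whose acetate comes from the oxidant; in 10 the carbonyl stands on the former phenol carbon, the bridge-bearing carbon is the blocked β-position, and the CH next to the C(OMe)(OAc) carbon is the only open conjugate (δ) position. The caesium phenoxide of ring B should add there in a 1,6-oxa-Michael sense to give 11, and E1-like loss of acetate from the dienol(ate) to a methoxy-stabilised cation followed by loss of the proton on the aryloxy-bearing carbon restores the benzene ring with the aryloxy group ortho to the retained methoxy group. The closest known reaction type is the conjugate addition–rearomatisation of quinone monoketals and orthoquinol acetates with carbon, nitrogen and sulfur nucleophiles (oxidative nucleophilic substitution of hydrogen), here extended to an intramolecular phenoxide. The 17-membered ring closes by 17-endo-trig attack of oxygen on the dienone terminus, the chain being stiffened by four arene units. No stereocentre results, since the sp3 centres of 10 and 11 are racemic, transient and erased on rearomatisation. Chemoselectivity for ring A over the p-alkylphenol of ring B rests on the faster iodine(III) dearomatisation of o-methoxyphenols at low temperature with one equivalent of oxidant in a non-nucleophilic solvent, regioselectivity on the single unblocked acceptor carbon under basic aprotic conditions that keep the acetoxy carbon from ionising before addition, and the irreversible loss of acetate should pull the reversible addition forward while high dilution holds back dienone dimerisation and oligomers.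

**Step 7**
Reactants: 12 macrocyclic tri-O-methyl ether
Product: 13 target CNP0114693.0
Conditions: BBr3 (excess), CH2Cl2, −78 °C → rt; then degassed H2O/MeOH quench
Reagents that add atoms: none
Why: Lewis-acid ether cleavage in which BBr3 coordinates each methoxy oxygen and bromide removes the methyl group by SN2, while the diaryl ether C–O bonds are not cleaved; degassed acidic work-up protects the catechol and pyrogallol-type rings from air oxidation.

**Compound list**
1 | 4-(benzyloxy)benzyl chloride | ClCc1ccc(OCc2ccccc2)cc1 | starting material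
2 | [4-(benzyloxy)benzyl]triphenylphosphonium chloride | [Cl-].c1ccc(cc1)COc1ccc(C[P+](c2ccccc2)(c2ccccc2)c2ccccc2)cc1 | intermediate
3 | (2-hydroxybenzyl)triphenylphosphonium bromide | [Br-].Oc1ccccc1C[P+](c1ccccc1)(c1ccccc1)c1ccccc1 | starting material
4 | 3-(benzyloxy)-4-methoxybenzaldehyde | COc1ccc(C=O)cc1OCc1ccccc1 | starting material
5 | 2-[2-(3-benzyloxy-4-methoxyphenyl)ethenyl]phenol (E/Z mixture) | COc1ccc(C=Cc2ccccc2O)cc1OCc1ccccc1 | intermediate
6 | 2-fluoro-3,4-dimethoxybenzaldehyde | COc1ccc(C=O)c(F)c1OC | starting material
7 | 2-{2-[2-(3-benzyloxy-4-methoxyphenyl)ethenyl]phenoxy}-3,4-dimethoxybenzaldehyde (E/Z mixture) | COc1ccc(C=Cc2ccccc2Oc2c(C=O)ccc(OC)c2OC)cc1OCc1ccccc1 | intermediate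
8 | 1-benzyloxy-4-{2-[2-(2-{2-[3-(benzyloxy)-4-methoxyphenyl]ethenyl}phenoxy)-3,4-dimethoxyphenyl]ethenyl}benzene (E/Z mixture at both alkenes) | COc1ccc(C=Cc2ccccc2Oc2c(C=Cc3ccc(OCc4ccccc4)cc3)ccc(OC)c2OC)cc1OCc1ccccc1 | intermediate
9 | 5-[2-(2-{6-[2-(4-hydroxyphenyl)ethyl]-2,3-dimethoxyphenoxy}phenyl)ethyl]-2-methoxyphenol | COc1ccc(CCc2ccccc2Oc2c(CCc3ccc(O)cc3)ccc(OC)c2OC)cc1O | intermediate
10 | 6-acetoxy-3-[2-(2-{6-[2-(4-hydroxyphenyl)ethyl]-2,3-dimethoxyphenoxy}phenyl)ethyl]-6-methoxycyclohexa-2,4-dien-1-one (racemic orthoquinol acetate, not isolated) | COC1(OC(C)=O)C=CC(CCc2ccccc2Oc2c(CCc3ccc(O)cc3)ccc(OC)c2OC)=CC1=O | intermediate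
11 | macrocyclic 1,6-adduct drawn as its dienol: ring-B oxygen bonded to the sp3 CH next to the C(OMe)(OAc) carbon of the former ring A (diastereomer mixture, not isolated) | OC1=CC2=CC(C1(OC)OC(C)=O)Oc1ccc(cc1)CCc1ccc(OC)c(OC)c1Oc1ccccc1CC2 | intermediate
12 | macrocyclic tri-O-methyl ether of the target (ring A: free OH, OMe on the carbon between C–OH and C–OAr; ring C: two OMe) | Oc1cc2cc(c1OC)Oc1ccc(cc1)CCc1ccc(OC)c(OC)c1Oc1ccccc1CC2 | intermediate
13 | CNP0114693.0 | Oc1cc2cc(c1O)Oc1ccc(cc1)CCc1ccc(O)c(O)c1Oc1ccccc1CC2 | target

**Totals**
Total step count: 7. Longest linear sequence: 6 steps (steps 2–7, from 3 and 4).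

**Steps most likely to fail**

1. Step 6 (Proposed new method). The oxidant may also attack the ring-B phenol. The dienone may dimerise by cycloaddition before ring closure. The reversible oxa-addition may be outrun by acyl transfer from the acetate to the phenoxide, by C-attack of the phenoxide, or by intermolecular addition leading to oligomers. The fallback uses known chemistry, an intramolecular Ullmann ether macrocyclisation of an aryl bromide, which needs ring A as a brominated catechol dimethyl ether. It sets out from 3 and comes back at 13. Wittig reaction of 3 with commercial 3-bromo-4,5-dimethoxybenzaldehyde (t-BuOK, THF) should give 2-[2-(3-bromo-4,5-dimethoxyphenyl)ethenyl]phenol F1. SNAr of F1 with 6 (Cs2CO3, DMSO, 100 °C) should give 2-{2-[2-(3-bromo-4,5-dimethoxyphenyl)ethenyl]phenoxy}-3,4-dimethoxybenzaldehyde F2. Wittig reaction of F2 with 2 should give 1-benzyloxy-4-{2-[2-(2-[2-(3-bromo-4,5-dimethoxyphenyl)ethenyl]phenoxy)-3,4-dimethoxyphenyl]ethenyl}benzene F3. Diimide reduction (TsNHNH2, NaOAc, THF/H2O, reflux) should saturate both alkenes without touching the C–Br bond and give 1-benzyloxy-4-{2-[2-(2-[2-(3-bromo-4,5-dimethoxyphenyl)ethyl]phenoxy)-3,4-dimethoxyphenyl]ethyl}benzene F4. BCl3 with pentamethylbenzene (CH2Cl2, −78 °C) should remove the benzyl group and give 4-{2-[2-(2-[2-(3-bromo-4,5-dimethoxyphenyl)ethyl]phenoxy)-3,4-dimethoxyphenyl]ethyl}phenol F5. CuI, N,N-dimethylglycine and Cs2CO3 in dioxane at 100 °C under high dilution should close the ring to the macrocyclic tetra-O-methyl ether of the target F6. BBr3 as in step 7 should then give 13.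

2. Step 3. Substitution at a fluoride flanked by the formyl and a methoxy group by an ortho-substituted phenoxide may be slow, so prolonged heating could degrade the aldehyde and the stilbene. The fallback is a copper-catalysed Ullmann coupling with the bromide in place of SNAr; it sets out from 5 and comes back at 7. Commercial 2-bromo-3-hydroxy-4-methoxybenzaldehyde is methylated (MeI, K2CO3, DMF) to 2-bromo-3,4-dimethoxybenzaldehyde F7. Coupling of 5 with F7 (CuI, N,N-dimethylglycine, Cs2CO3, dioxane, 100 °C, Ar) should give 7.

3. Step 2. The ylide of 3 carries a phenoxide and may react sluggishly with the electron-rich aldehyde 4, leaving incomplete conversion and betaine side reactions. The fallback forms the same alkene by a Heck reaction instead of a carbonyl olefination; it sets out from 4 and comes back at 5. Methylenation of 4 (Ph3PCH3Br, t-BuOK, THF) should give 3-(benzyloxy)-4-methoxystyrene F8. Heck coupling of F8 with commercial 2-iodophenol (Pd(OAc)2, P(o-tol)3, Et3N, DMF, 100 °C) should give 5 as the E isomer.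

**Further compounds**
F1 | step 6 | 2-[2-(3-bromo-4,5-dimethoxyphenyl)ethenyl]phenol | COc1cc(C=Cc2ccccc2O)cc(Br)c1OC
F2 | step 6 | 2-{2-[2-(3-bromo-4,5-dimethoxyphenyl)ethenyl]phenoxy}-3,4-dimethoxybenzaldehyde | COc1cc(C=Cc2ccccc2Oc2c(C=O)ccc(OC)c2OC)cc(Br)c1OC
F3 | step 6 | 1-benzyloxy-4-{2-[2-(2-[2-(3-bromo-4,5-dimethoxyphenyl)ethenyl]phenoxy)-3,4-dimethoxyphenyl]ethenyl}benzene | COc1cc(C=Cc2ccccc2Oc2c(C=Cc3ccc(OCc4ccccc4)cc3)ccc(OC)c2OC)cc(Br)c1OC
F4 | step 6 | 1-benzyloxy-4-{2-[2-(2-[2-(3-bromo-4,5-dimethoxyphenyl)ethyl]phenoxy)-3,4-dimethoxyphenyl]ethyl}benzene | COc1cc(CCc2ccccc2Oc2c(CCc3ccc(OCc4ccccc4)cc3)ccc(OC)c2OC)cc(Br)c1OC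
F5 | step 6 | 4-{2-[2-(2-[2-(3-bromo-4,5-dimethoxyphenyl)ethyl]phenoxy)-3,4-dimethoxyphenyl]ethyl}phenol | COc1cc(CCc2ccccc2Oc2c(CCc3ccc(O)cc3)ccc(OC)c2OC)cc(Br)c1OC
F6 | step 6 | macrocyclic tetra-O-methyl ether of the target | COc1cc2cc(c1OC)Oc1ccc(cc1)CCc1ccc(OC)c(OC)c1Oc1ccccc1CC2
F7 | step 3 | 2-bromo-3,4-dimethoxybenzaldehyde | COc1ccc(C=O)c(Br)c1OC
F8 | step 2 | 3-(benzyloxy)-4-methoxystyrene | C=Cc1ccc(OC)c(OCc2ccccc2)c1
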